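**Strategy.** Ring B is not carried through the synthesis but assembled by a Danheiser benzannulation, and becomes a quinone only at the end. Numbering ring B as in isoflavans (C1′ bears the chroman, C2′ and C5′ are carbonyls, C3′ and C4′ carry OMe, C6′ is CH), a 3-(chromen-3-yl)cyclobutenone supplies C3′, C2′, C1′ and C6′ and the acetylene diether MeO–C≡C–OSi(iPr)3 supplies C4′ and C5′. One thermal cascade forms C3′–C4′ and C5′–C6′, exploiting the contiguous O–C3′/O–C4′/O–C5′ arc: C3′ emerges as a free phenol, C4′ as OMe, C5′ as silyl ether. The C3 stereocentre is set afterwards by asymmetric hydrogenation.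

Key step: step 8

Remark: 1, 5 and 10 are taken as commercial; diether 13 is a new, labile compound used crude; the sense of induction in step 10 is assigned by analogy, and the antipodal ligand is used if it proves opposite.

Step 1
Reactants: 1 2-hydroxy-3,4-dimethoxybenzaldehyde
Product: 3 2,5-dihydroxy-3,4-dimethoxybenzaldehyde, via aryl sulfate 2 (not isolated)
Conditions: K2S2O8, aq KOH, 0 °C to rt; then aq HCl, 90 °C
Reagents that add atoms: potassium peroxydisulfate, [K+].[K+].[O-]S(=O)(=O)OOS(=O)(=O)[O-]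
Why: Elbs persulfate oxidation, in which the phenoxide is attacked by peroxydisulfate at the free position para to oxygen and the aryl sulfate is then hydrolysed by acid, the formyl group surviving as in the classical oxidation of salicylaldehyde.

Step 2
Reactants: 3 2,5-dihydroxy-3,4-dimethoxybenzaldehyde
Product: 4 5-(benzyloxy)-2-hydroxy-3,4-dimethoxybenzaldehyde
Conditions: BnBr (1.05 equiv), K2CO3 (1 equiv), acetone, rt
Reagents that add atoms: benzyl bromide, BrCc1ccccc1
Why: Williamson etherification, selective because the 2-OH is held in a hydrogen bond to the formyl group so that only the 5-OH should be benzylated with one equivalent of weak base.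

Step 3
Reactants: 4 5-(benzyloxy)-2-hydroxy-3,4-dimethoxybenzaldehyde; 5 acrolein
Product: 6 6-(benzyloxy)-7,8-dimethoxy-2H-chromene-3-carbaldehyde
Conditions: K2CO3, 1,4-dioxane, reflux
Reagents that add atoms: none
Why: Oxa-Michael addition of the phenoxide to acrolein followed by intramolecular aldol condensation, the standard annulation of salicylaldehydes to 2H-chromene-3-carbaldehydes.

Step 4
Reactants: 6 6-(benzyloxy)-7,8-dimethoxy-2H-chromene-3-carbaldehyde
Product: 7 6-(benzyloxy)-3-ethynyl-7,8-dimethoxy-2H-chromene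
Conditions: Me3SiCHN2, LiN(iPr)2, THF, −78 °C to rt; aq NH4Cl
Reagents that add atoms: trimethylsilyldiazomethane, C[Si](C)(C)C=[N+]=[N-]
Why: Colvin homologation, in which the lithiated diazo reagent adds to the aldehyde, Peterson-type loss of silanolate gives a diazoalkene and the alkylidene carbene formed on N2 loss rearranges by 1,2-hydride shift to the terminal alkyne.

Step 5
Reactants: 7 6-(benzyloxy)-3-ethynyl-7,8-dimethoxy-2H-chromene
Product: 8 3-[6-(benzyloxy)-7,8-dimethoxy-2H-chromen-3-yl]-4,4-dichlorocyclobut-2-en-1-one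
Conditions: Cl3CCOCl, Zn–Cu couple, Et2O–DME, rt, slow addition
Reagents that add atoms: trichloroacetyl chloride, ClC(Cl)(Cl)C(Cl)=O
Why: Ketene–alkyne [2+2] cycloaddition of dichloroketene, whose carbonyl carbon bonds to the terminal alkyne carbon to give the 3-substituted cyclobutenone, the trisubstituted conjugated alkene of ring C being expected to react more slowly than the alkyne.

Step 6
Reactants: 8 3-[6-(benzyloxy)-7,8-dimethoxy-2H-chromen-3-yl]-4,4-dichlorocyclobut-2-en-1-one
Product: 9 3-[6-(benzyloxy)-7,8-dimethoxy-2H-chromen-3-yl]cyclobut-2-en-1-one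
Conditions: Zn, AcOH, TMEDA, EtOH, 0 °C to rt
Reagents that add atoms: none
Why: Reductive dechlorination of the α,α-dichloroketone by zinc under buffered conditions, the standard second stage of cyclobutenone synthesis, which should leave the strained enone and the benzyl ether intact.

Step 7
Reactants: 10 2-chloro-1,1-dimethoxyethane
Product: 13 1-methoxy-2-[(triisopropylsilyl)oxy]ethyne, via lithium methoxyacetylide 11 (not isolated), via lithium methoxyethynolate 12 (not isolated)
Conditions: LiNEt2 (3 equiv), THF, 0 °C; t-BuOOH/LiN(SiMe3)2, −78 to 0 °C; iPr3SiOTf, −78 °C; pentane extraction, used crude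
Reagents that add atoms: tert-butyl hydroperoxide, CC(C)(C)OO; triisopropylsilyl trifluoromethanesulfonate, CC(C)[Si](C(C)C)(C(C)C)OS(=O)(=O)C(F)(F)F
Why: Double elimination from the chloroacetal gives the alkoxyacetylide, electrophilic oxidation of the acetylide with lithium tert-butyl peroxide gives the ynolate, and a bulky silyl triflate silylates ynolates on oxygen (siloxyalkyne synthesis), the diether being used at once because acetylene diethers are labile.

Step 8
Reactants: 9 3-[6-(benzyloxy)-7,8-dimethoxy-2H-chromen-3-yl]cyclobut-2-en-1-one; 13 1-methoxy-2-[(triisopropylsilyl)oxy]ethyne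
Product: 17 5-[6-(benzyloxy)-7,8-dimethoxy-2H-chromen-3-yl]-2-methoxy-3-[(triisopropylsilyl)oxy]phenol, via vinylketene 14 (not isolated), via vinylcyclobutenone 15 (not isolated), via dienylketene 16 (not isolated)
Conditions: 13 (2 equiv), toluene, sealed tube, 80 °C, then 110 °C
Reagents that add atoms: none
Why: Danheiser benzannulation. Heating opens 9 by 4π electrocyclic ring opening to vinylketene 14, whose ketene C=C adds to the electron-rich alkyne in a [2+2] cycloaddition to give 15, which opens again (4π) to dienylketene 16, closes by 6π electrocyclisation and tautomerises to the phenol. The closest known reaction type is the benzannulation of cyclobutenones with siloxyalkynes and alkoxyalkynes, and acetylene diethers are established ketenophiles. Ring B is closed by the thermal 6π electrocyclisation of 16, which re-forms the C2′–C3′ bond broken in the first opening, after C3′–C4′ and C5′–C6′ were made in the [2+2] step; no lasting stereocentre is formed. The step needs regioselectivity in the ketene–alkyne union (ketene carbonyl carbon C3′ to the methoxy-bearing carbon C4′): both alkyne carbons are donor-activated, so the only handles are that the siloxy oxygen is expected to be the stronger π-donor in an alkyne, polarising the HOMO toward the methoxy-bearing carbon, and that the triisopropylsilyl group shields its own carbon. It also needs the diether to react with the ketene and not with the enone or the ring C alkene, which its nucleophilic character should secure.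

Step 9
Reactants: 17 5-[6-(benzyloxy)-7,8-dimethoxy-2H-chromen-3-yl]-2-methoxy-3-[(triisopropylsilyl)oxy]phenol
Product: 18 {5-[6-(benzyloxy)-7,8-dimethoxy-2H-chromen-3-yl]-2,3-dimethoxyphenoxy}tri(propan-2-yl)silane
Conditions: MeI, K2CO3, acetone, 40 °C
Reagents that add atoms: iodomethane, CI
Why: Williamson O-methylation of the only free phenol (C3′–OH), the silyl ether being meta to the phenoxide so that no silyl migration can occur.

Step 10
Reactants: 18 {5-[6-(benzyloxy)-7,8-dimethoxy-2H-chromen-3-yl]-2,3-dimethoxyphenoxy}tri(propan-2-yl)silane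
Product: 19 {5-[(3S)-6-(benzyloxy)-7,8-dimethoxy-3,4-dihydro-2H-chromen-3-yl]-2,3-dimethoxyphenoxy}tri(propan-2-yl)silane
Conditions: H2 (50 bar), [Ir(cod)((R)-tBu-PHOX)][B(C6H3(CF3)2)4] (2 mol %), CH2Cl2, rt
Reagents that add atoms: none
Why: Iridium-catalysed asymmetric hydrogenation of a trisubstituted aryl alkene with a chiral P,N-ligand catalyst, a reaction type established for 3-aryl-2H-chromenes, in which the C3 stereocentre is set by catalyst control of the alkene face (ligand enantiomer chosen to give 3S) and benzyl and silyl ethers are inert.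

Step 11
Reactants: 19 {5-[(3S)-6-(benzyloxy)-7,8-dimethoxy-3,4-dihydro-2H-chromen-3-yl]-2,3-dimethoxyphenoxy}tri(propan-2-yl)silane
Product: 20 5-[(3S)-6-(benzyloxy)-7,8-dimethoxy-3,4-dihydro-2H-chromen-3-yl]-2,3-dimethoxyphenol
Conditions: Bu4NF, AcOH, THF, 0 °C
Reagents that add atoms: none
Why: Fluoride-mediated cleavage of the aryl silyl ether, buffered with acetic acid so that the electron-rich phenoxide is not exposed to base and air.

Step 12
Reactants: 20 5-[(3S)-6-(benzyloxy)-7,8-dimethoxy-3,4-dihydro-2H-chromen-3-yl]-2,3-dimethoxyphenol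
Product: 21 5-[(3S)-6-(benzyloxy)-7,8-dimethoxy-3,4-dihydro-2H-chromen-3-yl]-2,3-dimethoxycyclohexa-2,5-diene-1,4-dione
Conditions: K2[ON(SO3)2] (2.5 equiv), aq KH2PO4, acetone, rt
Reagents that add atoms: potassium nitrosodisulfonate, [K+].[K+].[O]N(S(=O)(=O)[O-])S(=O)(=O)[O-]
Why: Teuber oxidation, in which the nitroxyl radical abstracts the phenolic hydrogen at C5′ and a second equivalent oxygenates the free para position C2′ to give the para-quinone, while ring A carries no free OH and should not be attacked.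

Step 13
Reactants: 21 5-[(3S)-6-(benzyloxy)-7,8-dimethoxy-3,4-dihydro-2H-chromen-3-yl]-2,3-dimethoxycyclohexa-2,5-diene-1,4-dione
Product: 23 5-[(3S)-6-hydroxy-7,8-dimethoxy-3,4-dihydro-2H-chromen-3-yl]-2,3-dimethoxycyclohexa-2,5-diene-1,4-dione, via hydroquinone 22 (not isolated)
Conditions: H2 (1 atm), Pd/C, EtOAc, rt; filter; air, rt
Reagents that add atoms: none
Why: Hydrogenolysis of the benzyl ether, during which the quinone is reduced to hydroquinone 22, followed by aerobic re-oxidation of that hydroquinone, the ring A para-alkoxyphenol being stable to air under neutral conditions and the stereocentre untouched.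

**Compound list**

1 | 2-hydroxy-3,4-dimethoxybenzaldehyde | COc1ccc(C=O)c(O)c1OC | starting material
2 | potassium 5-formyl-4-hydroxy-2,3-dimethoxyphenyl sulfate | COc1c(OC)c(O)c(C=O)cc1OS(=O)(=O)[O-].[K+] | intermediate
3 | 2,5-dihydroxy-3,4-dimethoxybenzaldehyde | COc1c(OC)c(O)c(C=O)cc1O | intermediate
4 | 5-(benzyloxy)-2-hydroxy-3,4-dimethoxybenzaldehyde | COc1c(OC)c(O)c(C=O)cc1OCc1ccccc1 | intermediate
5 | acrolein (prop-2-enal) | C=CC=O | starting material
6 | 6-(benzyloxy)-7,8-dimethoxy-2H-chromene-3-carbaldehyde | O=CC1=Cc2cc(OCc3ccccc3)c(OC)c(OC)c2OC1 | intermediate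
7 | 6-(benzyloxy)-3-ethynyl-7,8-dimethoxy-2H-chromene | C#CC1=Cc2cc(OCc3ccccc3)c(OC)c(OC)c2OC1 | intermediate
8 | 3-[6-(benzyloxy)-7,8-dimethoxy-2H-chromen-3-yl]-4,4-dichlorocyclobut-2-en-1-one | O=C1C=C(C2=Cc3cc(OCc4ccccc4)c(OC)c(OC)c3OC2)C1(Cl)Cl | intermediate
9 | 3-[6-(benzyloxy)-7,8-dimethoxy-2H-chromen-3-yl]cyclobut-2-en-1-one | O=C1C=C(C2=Cc3cc(OCc4ccccc4)c(OC)c(OC)c3OC2)C1 | intermediate
10 | 2-chloro-1,1-dimethoxyethane (chloroacetaldehyde dimethyl acetal) | COC(CCl)OC | starting material
11 | lithium methoxyacetylide | [Li]C#COC | intermediate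
12 | lithium 2-methoxyethynolate | [Li]OC#COC | intermediate
13 | 1-methoxy-2-[(triisopropylsilyl)oxy]ethyne | COC#CO[Si](C(C)C)(C(C)C)C(C)C | intermediate
14 | 3-[6-(benzyloxy)-7,8-dimethoxy-2H-chromen-3-yl]buta-1,3-dien-1-one (vinylketene) | O=C=CC(=C)C1=Cc2cc(OCc3ccccc3)c(OC)c(OC)c2OC1 | intermediate
15 | 4-{1-[6-(benzyloxy)-7,8-dimethoxy-2H-chromen-3-yl]ethenyl}-2-methoxy-3-[(triisopropylsilyl)oxy]cyclobut-2-en-1-one | COC1=C(O[Si](C(C)C)(C(C)C)C(C)C)C(C(=C)C2=Cc3cc(OCc4ccccc4)c(OC)c(OC)c3OC2)C1=O | intermediate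
16 | 5-[6-(benzyloxy)-7,8-dimethoxy-2H-chromen-3-yl]-2-methoxy-3-[(triisopropylsilyl)oxy]hexa-1,3,5-trien-1-one (dienylketene, C2 and C5 cis across C3=C4) | O=C=C(OC)/C(O[Si](C(C)C)(C(C)C)C(C)C)=C\C(=C)C1=Cc2cc(OCc3ccccc3)c(OC)c(OC)c2OC1 | intermediate
17 | 5-[6-(benzyloxy)-7,8-dimethoxy-2H-chromen-3-yl]-2-methoxy-3-[(triisopropylsilyl)oxy]phenol | COc1c(O)cc(C2=Cc3cc(OCc4ccccc4)c(OC)c(OC)c3OC2)cc1O[Si](C(C)C)(C(C)C)C(C)C | intermediate
18 | {5-[6-(benzyloxy)-7,8-dimethoxy-2H-chromen-3-yl]-2,3-dimethoxyphenoxy}tri(propan-2-yl)silane | COc1cc(C2=Cc3cc(OCc4ccccc4)c(OC)c(OC)c3OC2)cc(O[Si](C(C)C)(C(C)C)C(C)C)c1OC | intermediate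
19 | {5-[(3S)-6-(benzyloxy)-7,8-dimethoxy-3,4-dihydro-2H-chromen-3-yl]-2,3-dimethoxyphenoxy}tri(propan-2-yl)silane | COc1cc(cc(O[Si](C(C)C)(C(C)C)C(C)C)c1OC)[C@H]1COc2c(cc(OCc3ccccc3)c(OC)c2OC)C1 | intermediate
20 | 5-[(3S)-6-(benzyloxy)-7,8-dimethoxy-3,4-dihydro-2H-chromen-3-yl]-2,3-dimethoxyphenol | COc1cc(cc(O)c1OC)[C@H]1COc2c(cc(OCc3ccccc3)c(OC)c2OC)C1 | intermediate
21 | 5-[(3S)-6-(benzyloxy)-7,8-dimethoxy-3,4-dihydro-2H-chromen-3-yl]-2,3-dimethoxycyclohexa-2,5-diene-1,4-dione | COC1=C(OC)C(=O)C([C@H]2COc3c(cc(OCc4ccccc4)c(OC)c3OC)C2)=CC1=O | intermediate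
22 | 5-[(3S)-6-hydroxy-7,8-dimethoxy-3,4-dihydro-2H-chromen-3-yl]-2,3-dimethoxybenzene-1,4-diol | COc1c(OC)c(O)c(cc1O)[C@H]1COc2c(cc(O)c(OC)c2OC)C1 | intermediate
23 | 5-[(3S)-6-hydroxy-7,8-dimethoxy-3,4-dihydro-2H-chromen-3-yl]-2,3-dimethoxycyclohexa-2,5-diene-1,4-dione | COC1=C(OC)C(=O)C([C@H]2COc3c(cc(O)c(OC)c3OC)C2)=CC1=O | target

**Step count.** 13 steps in total; longest linear sequence 12 steps (steps 1 to 6 and 8 to 13), with step 7 as a one-step branch.

**Steps most likely to fail**

Step 8 (key step). The acetylene diether 13 may be lost by oligomerisation or silyl migration before the ketene traps it, or the ketene carbonyl carbon may bond to the siloxy-bearing alkyne carbon (poor regiocontrol), placing the silyl ether on C4′. The fallback sets out from 9 and comes back at 20; it uses a siloxyalkyne with only one donor-substituted carbon and installs the C4′ oxygen afterwards. (Trimethylsilyl)acetylene is lithiated with n-BuLi, oxidised with LiOOt-Bu and O-silylated with iPr3SiOTf to give 1-[(triisopropylsilyl)oxy]-2-(trimethylsilyl)ethyne F1. Heating 9 with F1 in toluene should give, with the regiochemistry fixed by the single siloxy donor, 5-[6-(benzyloxy)-7,8-dimethoxy-2H-chromen-3-yl]-3-[(triisopropylsilyl)oxy]-2-(trimethylsilyl)phenol F2. Methylation (MeI, K2CO3) gives the methyl ether F3, hydrogenation as in step 10 gives the (3S)-isoflavan F4, and ipso-iododesilylation (ICl, CH2Cl2, −78 °C) gives the aryl iodide F5. Copper-catalysed methoxylation (NaOMe, CuI, MeOH–DMF, 100 °C), which also cleaves the silyl ether, returns phenol 20.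

Step 5. Dichloroketene may add to the electron-rich C3=C4 alkene of ring C in competition with the alkyne, or the enyne may oligomerise under the Lewis-acidic zinc salts. The fallback sets out from 6 and comes back at 19; it removes the alkene before any ketene chemistry. Reduction of 6 (NaBH4, CeCl3, MeOH) gives [6-(benzyloxy)-7,8-dimethoxy-2H-chromen-3-yl]methanol F6. Iridium-catalysed asymmetric hydrogenation with the catalyst family of step 10 gives the (3S)-alcohol F7, and oxidation with Dess–Martin periodinane gives the (3R)-aldehyde F8. Colvin homologation at −78 °C gives the (3S)-alkyne F9. Dichloroketene cycloaddition gives the dichlorocyclobutenone F10 and zinc dechlorination gives the cyclobutenone F11. Benzannulation with 13 as in step 8 gives the (3S)-phenol F12, whose methylation (MeI, K2CO3) gives 19.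

Step 10. Poor facial selectivity, or inhibition of the cationic catalyst by the many ether oxygens, may leave the stereocentre insufficiently controlled. The fallback sets out from 18 and comes back at 20; it replaces asymmetric catalysis by resolution. Hydrogenation without stereocontrol over [Ir(cod)(PCy3)(py)]PF6 gives the racemic isoflavan F13, desilylation (Bu4NF, AcOH) gives the racemic phenol F14, and preparative chromatography on a chiral stationary phase separates the enantiomers, the (3S)-enantiomer being 20.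

**Further compounds**

F1 | step 8 | 1-[(triisopropylsilyl)oxy]-2-(trimethylsilyl)ethyne | C[Si](C)(C)C#CO[Si](C(C)C)(C(C)C)C(C)C
F2 | step 8 | 5-[6-(benzyloxy)-7,8-dimethoxy-2H-chromen-3-yl]-3-[(triisopropylsilyl)oxy]-2-(trimethylsilyl)phenol | C[Si](C)(C)c1c(O)cc(cc1O[Si](C(C)C)(C(C)C)C(C)C)C1=Cc2cc(OCc3ccccc3)c(OC)c(OC)c2OC1
F3 | step 8 | {5-[6-(benzyloxy)-7,8-dimethoxy-2H-chromen-3-yl]-3-methoxy-2-(trimethylsilyl)phenoxy}tri(propan-2-yl)silane | COc1cc(cc(O[Si](C(C)C)(C(C)C)C(C)C)c1[Si](C)(C)C)C1=Cc2cc(OCc3ccccc3)c(OC)c(OC)c2OC1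
F4 | step 8 | {5-[(3S)-6-(benzyloxy)-7,8-dimethoxy-3,4-dihydro-2H-chromen-3-yl]-3-methoxy-2-(trimethylsilyl)phenoxy}tri(propan-2-yl)silane | COc1cc(cc(O[Si](C(C)C)(C(C)C)C(C)C)c1[Si](C)(C)C)[C@H]1COc2c(cc(OCc3ccccc3)c(OC)c2OC)C1
F5 | step 8 | {5-[(3S)-6-(benzyloxy)-7,8-dimethoxy-3,4-dihydro-2H-chromen-3-yl]-2-iodo-3-methoxyphenoxy}tri(propan-2-yl)silane | COc1cc(cc(O[Si](C(C)C)(C(C)C)C(C)C)c1I)[C@H]1COc2c(cc(OCc3ccccc3)c(OC)c2OC)C1
F6 | step 5 | [6-(benzyloxy)-7,8-dimethoxy-2H-chromen-3-yl]methanol | OCC1=Cc2cc(OCc3ccccc3)c(OC)c(OC)c2OC1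
F7 | step 5 | [(3S)-6-(benzyloxy)-7,8-dimethoxy-3,4-dihydro-2H-chromen-3-yl]methanol | OC[C@H]1COc2c(cc(OCc3ccccc3)c(OC)c2OC)C1
F8 | step 5 | (3R)-6-(benzyloxy)-7,8-dimethoxy-3,4-dihydro-2H-chromene-3-carbaldehyde | O=C[C@H]1COc2c(cc(OCc3ccccc3)c(OC)c2OC)C1
F9 | step 5 | (3S)-6-(benzyloxy)-3-ethynyl-7,8-dimethoxy-3,4-dihydro-2H-chromene | C#C[C@H]1COc2c(cc(OCc3ccccc3)c(OC)c2OC)C1
F10 | step 5 | 3-[(3S)-6-(benzyloxy)-7,8-dimethoxy-3,4-dihydro-2H-chromen-3-yl]-4,4-dichlorocyclobut-2-en-1-one | O=C1C=C([C@H]2COc3c(cc(OCc4ccccc4)c(OC)c3OC)C2)C1(Cl)Cl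
F11 | step 5 | 3-[(3S)-6-(benzyloxy)-7,8-dimethoxy-3,4-dihydro-2H-chromen-3-yl]cyclobut-2-en-1-one | O=C1C=C([C@H]2COc3c(cc(OCc4ccccc4)c(OC)c3OC)C2)C1
F12 | step 5 | 5-[(3S)-6-(benzyloxy)-7,8-dimethoxy-3,4-dihydro-2H-chromen-3-yl]-2-methoxy-3-[(triisopropylsilyl)oxy]phenol | COc1c(O)cc(cc1O[Si](C(C)C)(C(C)C)C(C)C)[C@H]1COc2c(cc(OCc3ccccc3)c(OC)c2OC)C1
F13 | step 10 | racemic {5-[6-(benzyloxy)-7,8-dimethoxy-3,4-dihydro-2H-chromen-3-yl]-2,3-dimethoxyphenoxy}tri(propan-2-yl)silane | COc1cc(cc(O[Si](C(C)C)(C(C)C)C(C)C)c1OC)C1COc2c(cc(OCc3ccccc3)c(OC)c2OC)C1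
F14 | step 10 | racemic 5-[6-(benzyloxy)-7,8-dimethoxy-3,4-dihydro-2H-chromen-3-yl]-2,3-dimethoxyphenol | COc1cc(cc(O)c1OC)C1COc2c(cc(OCc3ccccc3)c(OC)c2OC)C1
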